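Remark: C2 is taken as (S) (priorities O1 > ring-B carbon > C3 > H); the carbinol of 15 carries the same descriptor because its C–O bond is kept, and atom mapping of the annulation (triflate carbon of 8 → C8a, silyl carbon → C4a, chlorine → C5, acetal oxygen → C7) showed no structure in need of correction.

## Structural features

The target 20 is a flavanone: a benzo ring A fused to a dihydropyranone ring C (chroman-4-one), with an aryl ring B attached at C2. Ring A carries a single free phenol at C7. Ring B is a symmetric 4-methoxyphenyl unit flanked at C3' and C5' by two 3-methylbut-2-enyl (prenyl) chains. The only stereocentre is C2 (S); it is benzylic, bears the ring oxygen O1 and lies β to the C4 ketone, with no neighbouring stereocentre. This arrangement is fragile: base or heat can open ring C by E1cB cleavage of O1–C2 to a 2'-hydroxychalcone, whose reclosure is racemic. The prenyl alkenes rule out catalytic hydrogenation and strong acid or electrophiles. The real difficulty is therefore to close ring C on an enantiopure C2 without passing through the chalcone, and to place the ring-A oxygen correctly. The key step uses the fact that O1 (on C8a) and the carbonyl C4 (on C4a) sit on adjacent ring-A carbons, which is the pattern left when an aryne C4a≡C8a takes up an alkoxide oxygen and an acyl carbon. The free C5 position next to C4a can hold a temporary chlorine that steers this addition.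

## Logic of the disconnections

**20 ⇒ 19.** The C7 O–H bond is traced back to an acetal O–C bond. A free phenol would add to an aryne and would hinder palladium insertion as its phenoxide, so the oxygen must be masked through steps 4–10. The skeleton is unchanged. The forward step must use acid mild enough for the prenyl alkenes and for C2.

**19 ⇒ 18.** The C5–H bond is replaced by C5–Cl. The chlorine is the control element of the annulation and has no other function. The forward step must cleave C–Cl reductively without touching the alkenes, the ketone or the base-labile ring C.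

**18 ⇒ 15 + 8 (through 16 and 17).** O1–C8a and C4–C4a are cut, the two bonds that join ring A to ring C. The molecule falls into two halves of similar size and ring C is formed in one operation. The stereocentre stays in 15 and its C–O bond is not touched. The forward step needs oxygen attack at the aryne carbon remote from chlorine, acylation of the aryl anion faster than protonation, and an alkoxide 16 that survives long enough to be captured.

**8 ⇒ 7 ⇒ 3 ⇒ 2 ⇒ 1.** The acetal O–C bond of 8, then the sulfonate O–S and aryl C–Si bonds of 7, then the O–Si bonds of 3 and the C–Br bond of 2 are removed in turn. Because 1 is symmetric, bromination has only one productive kind of site. The bromine then decides which oxygen delivers silicon to carbon and is triflated, so the two oxygens are told apart without a selective protection. The forward steps require clean monobromination, and a bromine–lithium exchange with silyl shift that is faster than loss of LiCl from 4.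

**15 ⇒ 14.** The C2–H bond is cut, so the carbinol comes from a ketone by reagent-controlled reduction. This reduces the stereochemical problem to the choice of one catalyst enantiomer. The catalyst must distinguish the aryl group from CH2CO2Me and leave the alkenes alone.

**14 ⇒ 12 + 13.** The C3–C4 bond is cut (crossed Claisen). Carbon C4 is then supplied by a one-carbon electrophile. The enolate of 12 must be acylated on carbon and the product held as its enolate.

**12 ⇒ 10 + 11, 10 ⇒ 9.** Both aryl–CH2 bonds are cut in one twofold coupling that uses the symmetry of ring B, and the methyl ether is traced to the phenol of 9. The coupling must deliver the linear (α) prenyl isomer twice.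

## Other disconnections considered

**Alternative 1:** The cut runs through ring A at C8–C8a and C4a–C5, so ring A is built onto an existing, already (S)-configured ring C.
- Forward step: the siloxy diene A3, (E)-1-methoxy-3-(trimethylsilyloxy)buta-1,3-diene, would add across the sulfinyl-activated enone double bond of A2, (2S)-2-[4-methoxy-3,5-bis(3-methylbut-2-en-1-yl)phenyl]-5-(phenylsulfinyl)-2,3-dihydro-4H-pyran-4-one. Its CH2 terminus would bond to the β-carbon (C8a) and its methoxy-bearing terminus to the α-carbon (C4a). Loss of the sulfinyl group as its sulfenic acid and of the methoxy group as the alcohol would aromatise the adduct to A1, (S)-2-[4-methoxy-3,5-bis(3-methylbut-2-en-1-yl)phenyl]-7-(trimethylsilyloxy)chroman-4-one, one desilylation away from 20.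
- Origin of A2: aldehyde A4, 4-methoxy-3,5-bis(3-methylbut-2-en-1-yl)benzaldehyde, would undergo an enantioselective hetero-Diels–Alder reaction with A3 to give A5, (S)-2-[4-methoxy-3,5-bis(3-methylbut-2-en-1-yl)phenyl]-2,3-dihydro-4H-pyran-4-one, followed by sulfenylation at C5 and oxidation at sulfur.
- In favour: the polarity of A3 places the C7 oxygen without a directing group; no halogen has to be removed; the stereocentres formed in the cycloaddition disappear on aromatisation, so facial selectivity does not matter; the flavanone never meets a strong base. On all four points it is the equal or the better of the chosen plan, and its end game (one desilylation) is better than hydrodechlorination plus acetal cleavage.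
- Against: the dienophile double bond of A2 is a trisubstituted vinylogous ester, electron-rich at its β-carbon, so the cycloaddition is expected to need heat. Under heat A2 and A1 can open across O1–C2, which endangers C2. A3 is used twice and is sensitive to hydrolysis. Sulfenylation of A5 at C5 must compete with enolisation towards C3.
- Comparison: structurally it is linear and builds an aromatic ring that the chosen plan buys ready-made. Mechanistically the cycloaddition is well understood, whereas the chosen annulation is untested, which is a point for the alternative. In step count it should be about as long in the longest line and shorter in total. The chosen plan is preferred for its convergence and because its stereocentre comes from a very dependable ketone reduction.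

**Alternative 2:** The cut is C4–C4a only; O1–C8a is already present in an aryl ether.
- Forward step: bromine–lithium exchange on A7, (S)-3-[2-bromo-5-(triisopropylsilyloxy)phenoxy]-N-methoxy-N-methyl-3-[4-methoxy-3,5-bis(3-methylbut-2-en-1-yl)phenyl]propanamide, would give an aryllithium at C4a that adds to the amide carbonyl (Parham cyclization) and, after work-up, A6, (S)-2-[4-methoxy-3,5-bis(3-methylbut-2-en-1-yl)phenyl]-7-(triisopropylsilyloxy)chroman-4-one.
- Origin of A7: Mitsunobu etherification of A9, methyl (R)-3-hydroxy-3-[4-methoxy-3,5-bis(3-methylbut-2-en-1-yl)phenyl]propanoate, with A8, 2-bromo-5-(triisopropylsilyloxy)phenol, with inversion, then aminolysis of the ester.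
- In favour: every reaction type is established on this substrate class; the bromine fixes the regiochemistry; no dehalogenation follows; the ketone is released from a stable tetrahedral chelate only on cold quench, so the flavanone is not exposed to base. On precedent and on protection of the product it is better than the chosen plan.
- Against: the carbinol C–O bond is broken and remade at an electron-rich benzylic centre, where ionisation (loss of enantiopurity) and elimination to the cinnamate compete with clean inversion. The β-aryloxy carbonyl unit of A7 can lose aryloxide by E1cB when it meets the organolithium. A8 requires a regioselective monoprotection.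
- Comparison: the chosen plan keeps the carbinol C–O bond intact, which is its main structural advantage, and forms both ring bonds at once, where the alternative needs three operations (ether, amide, cyclization). In total steps the alternative should be slightly shorter; its longest line is one step longer. It serves as the fallback for step 9.

**Alternative 3:** The cut is O1–C8a only; the C4–C4a bond is already present in an aryl ketone.
- Forward step: the alkoxide of A11, (S)-1-[2-fluoro-4-(methoxymethoxy)phenyl]-3-hydroxy-3-[4-methoxy-3,5-bis(3-methylbut-2-en-1-yl)phenyl]propan-1-one, would attack C8a of the ortho-fluoroaryl ketone and expel fluoride (SNAr through a Meisenheimer adduct). This gives A10, (S)-7-(methoxymethoxy)-2-[4-methoxy-3,5-bis(3-methylbut-2-en-1-yl)phenyl]chroman-4-one, which is identical with 19.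
- Origin of A11: an enantioselective aldol reaction of the methyl ketone A12, 1-[2-fluoro-4-(methoxymethoxy)phenyl]ethan-1-one, with aldehyde A4.
- In favour: like the chosen plan it keeps the carbinol C–O bond, so C2 is formed with retention (equal). It needs no chlorine and no dehalogenation (better). Intramolecular SNAr is a known closure (better on precedent). It should be the shortest of all the plans (better).
- Against: the alkoxide of a β-hydroxy aryl ketone fragments by retro-aldol and dehydrates to the chalcone more readily than the ester alkoxide 16. The fluoroarene is activated only by one ortho carbonyl, whose pull is reduced by the para alkoxy group, so the closure would need the heat and base that favour both side reactions. A highly enantioselective aldol of an aryl methyl ketone with an aromatic aldehyde is itself hard.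
- Comparison: both plans form O1–C8a from a chiral alkoxide. The chosen plan uses an aryne, which reacts at or below room temperature, and forms the second bond in the same operation, at the price of an unprecedented tandem and two extra end-game steps. The alternative uses proven chemistry but its risk lies in the stability and the enantioselective preparation of A11.

Key step: step 9

## Route

Step 1
Reactants: 1 5-chlorobenzene-1,3-diol (5-chlororesorcinol)
Product: 2 4-bromo-5-chlorobenzene-1,3-diol
Conditions: NBS (1.0 equiv), MeCN, −30 → 0 °C
Reagents that add atoms: N-bromosuccinimide, O=C1CCC(=O)N1Br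
Why: Electrophilic aromatic bromination; the two positions of 1 that are para to one hydroxyl and ortho to the other are equivalent by symmetry and far more reactive than the position between the hydroxyls, so one equivalent of NBS at low temperature should give a single monobromide with bromine already next to chlorine.

Step 2
Reactants: 2 4-bromo-5-chlorobenzene-1,3-diol
Product: 3 4-bromo-5-chloro-1,3-bis(trimethylsilyloxy)benzene
Conditions: HMDS, THF, 65 °C; evaporate, use crude
Reagents that add atoms: hexamethyldisilazane, C[Si](C)(C)N[Si](C)(C)C
Why: O-Silylation of both phenols by the silazane, driven by loss of ammonia; no selectivity is needed at this stage.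

Step 3
Reactants: 3 4-bromo-5-chloro-1,3-bis(trimethylsilyloxy)benzene
Product: 7 3-chloro-5-hydroxy-2-(trimethylsilyl)phenyl trifluoromethanesulfonate, via aryllithium 4 (not isolated), via lithium aryloxide 5 (not isolated), via silyl ether triflate 6 (not isolated)
Conditions: n-BuLi (1.05 equiv), THF, −90 °C; Tf2O, −90 → −60 °C; then 10% aq citric acid, MeOH, rt
Reagents that add atoms: trifluoromethanesulfonic anhydride, O=S(=O)(OS(=O)(=O)C(F)(F)F)C(F)(F)F
Why: Bromine–lithium exchange followed by a 1,3 O→C silyl shift (retro-Brook rearrangement) from the only ortho silyloxy group should outrun loss of LiCl from 4 at this temperature; only the aryloxide 5 so released is triflated, which tells the two oxygens apart, and the remaining aryl O–Si bond of 6 falls to mild acid while the C–Si bond, deactivated by the neighbouring triflate and chlorine, is kept.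

Step 4
Reactants: 7 3-chloro-5-hydroxy-2-(trimethylsilyl)phenyl trifluoromethanesulfonate
Product: 8 3-chloro-5-(methoxymethoxy)-2-(trimethylsilyl)phenyl trifluoromethanesulfonate
Conditions: MOMCl, iPr2NEt, CH2Cl2, 0 °C → rt
Reagents that add atoms: chloromethyl methyl ether, COCCl
Why: O-Alkylation of the acidic phenol by the chloromethyl ether under amine base (acetal protection); triflate and aryl silane are inert in the absence of fluoride.

Step 5
Reactants: 9 1-(3,5-dibromo-4-hydroxyphenyl)ethan-1-one
Product: 10 1-(3,5-dibromo-4-methoxyphenyl)ethan-1-one
Conditions: MeI, K2CO3, DMF, rt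
Reagents that add atoms: iodomethane, CI
Why: Williamson ether synthesis on the acidic 2,6-dibromophenol; carbonate does not enolise the methyl ketone.

Step 6
Reactants: 10 1-(3,5-dibromo-4-methoxyphenyl)ethan-1-one; 11 4,4,5,5-tetramethyl-2-(3-methylbut-2-en-1-yl)-1,3,2-dioxaborolane (3 equiv)
Product: 12 1-[4-methoxy-3,5-bis(3-methylbut-2-en-1-yl)phenyl]ethan-1-one
Conditions: PdCl2(IPent)(3-chloropyridine) (4 mol %), KOH (5 M aq), THF, 70 °C
Reagents that add atoms: none
Why: Twofold Suzuki–Miyaura coupling; with the bulky carbene IPent (1,3-bis[2,6-di(pentan-3-yl)phenyl]imidazol-2-ylidene) on palladium, reductive elimination is expected at the less hindered allyl terminus, giving the linear prenyl group at both positions; an aryl methyl ketone tolerates aqueous hydroxide under these conditions and is not allylated by the boronate.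

Step 7
Reactants: 12 1-[4-methoxy-3,5-bis(3-methylbut-2-en-1-yl)phenyl]ethan-1-one; 13 dimethyl carbonate (excess)
Product: 14 methyl 3-[4-methoxy-3,5-bis(3-methylbut-2-en-1-yl)phenyl]-3-oxopropanoate
Conditions: NaH (2.5 equiv), THF, 65 °C; AcOH quench
Reagents that add atoms: none
Why: Crossed Claisen condensation of the ketone enolate with the non-enolisable carbonate; the β-keto ester leaves the equilibrium as its sodium enolate, which drives the C-acylation to completion.

Step 8
Reactants: 14 methyl 3-[4-methoxy-3,5-bis(3-methylbut-2-en-1-yl)phenyl]-3-oxopropanoate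
Product: 15 methyl (S)-3-hydroxy-3-[4-methoxy-3,5-bis(3-methylbut-2-en-1-yl)phenyl]propanoate
Conditions: RuCl[(S,S)-TsDPEN](p-cymene) (1 mol %), HCO2H/Et3N (5:2), DMF, 40 °C
Reagents that add atoms: none
Why: Noyori–Ikariya asymmetric transfer hydrogenation; hydride and proton are passed from the ruthenium hydride amine to the ketone in an outer-sphere six-membered transition state with the aryl ring under the η6-arene, the facial preference that turns acetophenone into the (S)-alcohol with the (S,S) ligand, and since aryl outranks CH2CO2Me as phenyl outranks methyl, the (S)-carbinol is expected; isolated trisubstituted alkenes are not reduced.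

Step 9
Reactants: 15 methyl (S)-3-hydroxy-3-[4-methoxy-3,5-bis(3-methylbut-2-en-1-yl)phenyl]propanoate; 8 3-chloro-5-(methoxymethoxy)-2-(trimethylsilyl)phenyl trifluoromethanesulfonate (1.6 equiv)
Product: 18 (S)-5-chloro-7-(methoxymethoxy)-2-[4-methoxy-3,5-bis(3-methylbut-2-en-1-yl)phenyl]chroman-4-one, via potassium alkoxide 16 (not isolated), via chloroaryne 17 (not isolated)
Conditions: KH (1.0 equiv), THF, 0 °C; then 8, CsF (3 equiv), 18-crown-6, THF, −20 °C → rt; sat. aq NH4Cl
Reagents that add atoms: none
Why: Proposed new method: fluoride attacks silicon of 8 and the aryl anion expels triflate to give aryne 17, whose triple bond is distorted by the adjacent C–Cl bond so that the carbon remote from chlorine is the more electrophilic one; alkoxide 16 should add there through oxygen (O1–C8a), leaving the carbanion at C4a next to chlorine, where induction stabilises it, while the alkoxy group at the future C7 exerts only a weak opposing bias. The closest known reaction types are the fluoride-mediated annulation of arynes with salicylate esters to xanthones, the formal insertion of arynes into the C–O bond of carboxylic acids that leads to chroman-4-ones, and the O-arylation of alkoxides by arynes; the new element is an aliphatic β-alkoxide ester as the two-atom partner. The aryl anion then adds to the ester carbonyl in a 6-exo-trig closure of ring C, and loss of methoxide gives the ketone (C4–C4a). No stereocentre is created: C2 is the carbinol carbon of 15, its C–O bond is never broken, and the (S) descriptor is carried over unchanged. The step needs regioselective oxygen attack, which the chlorine secures, and acylation rather than protonation of the aryl anion, which is served by making 16 with KH (no conjugate acid remains) in THF (a poor proton donor). It also needs 16 to be captured before retro-aldol cleavage, hence the low temperature and the excess of 8, which is also meant to consume the liberated methoxide before it can open ring C of 18; alkoxide that is silylated by 8 is returned by fluoride.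

Step 10
Reactants: 18 (S)-5-chloro-7-(methoxymethoxy)-2-[4-methoxy-3,5-bis(3-methylbut-2-en-1-yl)phenyl]chroman-4-one
Product: 19 (S)-7-(methoxymethoxy)-2-[4-methoxy-3,5-bis(3-methylbut-2-en-1-yl)phenyl]chroman-4-one
Conditions: Pd(OAc)2 (5 mol %), XPhos (10 mol %), HCO2Na (3 equiv), DMF, 70 °C
Reagents that add atoms: none
Why: Palladium-catalysed hydrodehalogenation; zerovalent palladium bearing the bulky biaryl phosphine inserts into the C–Cl bond, which the ortho carbonyl activates, chloride is exchanged for formate, loss of CO2 gives the aryl palladium hydride and reductive elimination gives the arene; formate is too weak a base to open ring C and the ligated hydride should not add to trisubstituted alkenes.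

Step 11
Reactants: 19 (S)-7-(methoxymethoxy)-2-[4-methoxy-3,5-bis(3-methylbut-2-en-1-yl)phenyl]chroman-4-one
Product: 20 (S)-7-hydroxy-2-[4-methoxy-3,5-bis(3-methylbut-2-en-1-yl)phenyl]chroman-4-one
Conditions: HCl (2 M aq), MeOH/THF, 40 °C
Reagents that add atoms: none
Why: Acid-catalysed acetal cleavage with transfer of the methoxymethyl group to methanol; the aryloxy group para to the carbonyl is a good leaving group, so dilute acid suffices, and the methyl ether, the prenyl alkenes and C2 are expected to be stable under these conditions.

## Compound list

1 | 5-chlorobenzene-1,3-diol (5-chlororesorcinol) | Oc1cc(O)cc(Cl)c1 | starting material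
2 | 4-bromo-5-chlorobenzene-1,3-diol | Oc1cc(O)c(Br)c(Cl)c1 | intermediate
3 | 4-bromo-5-chloro-1,3-bis(trimethylsilyloxy)benzene | C[Si](C)(C)Oc1cc(O[Si](C)(C)C)c(Br)c(Cl)c1 | intermediate
4 | [2-chloro-4,6-bis(trimethylsilyloxy)phenyl]lithium | C[Si](C)(C)Oc1cc(O[Si](C)(C)C)c([Li])c(Cl)c1 | intermediate (not isolated)
5 | lithium 3-chloro-2-(trimethylsilyl)-5-(trimethylsilyloxy)phenolate | [Li+].[O-]c1cc(O[Si](C)(C)C)cc(Cl)c1[Si](C)(C)C | intermediate (not isolated)
6 | 3-chloro-2-(trimethylsilyl)-5-(trimethylsilyloxy)phenyl trifluoromethanesulfonate | C[Si](C)(C)Oc1cc(Cl)c([Si](C)(C)C)c(OS(=O)(=O)C(F)(F)F)c1 | intermediate (not isolated)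
7 | 3-chloro-5-hydroxy-2-(trimethylsilyl)phenyl trifluoromethanesulfonate | Oc1cc(Cl)c([Si](C)(C)C)c(OS(=O)(=O)C(F)(F)F)c1 | intermediate
8 | 3-chloro-5-(methoxymethoxy)-2-(trimethylsilyl)phenyl trifluoromethanesulfonate | COCOc1cc(Cl)c([Si](C)(C)C)c(OS(=O)(=O)C(F)(F)F)c1 | intermediate
9 | 1-(3,5-dibromo-4-hydroxyphenyl)ethan-1-one | CC(=O)c1cc(Br)c(O)c(Br)c1 | starting material
10 | 1-(3,5-dibromo-4-methoxyphenyl)ethan-1-one | CC(=O)c1cc(Br)c(OC)c(Br)c1 | intermediate
11 | 4,4,5,5-tetramethyl-2-(3-methylbut-2-en-1-yl)-1,3,2-dioxaborolane (prenylboronic acid pinacol ester) | CC(C)=CCB1OC(C)(C)C(C)(C)O1 | starting material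
12 | 1-[4-methoxy-3,5-bis(3-methylbut-2-en-1-yl)phenyl]ethan-1-one | COc1c(CC=C(C)C)cc(C(C)=O)cc1CC=C(C)C | intermediate
13 | dimethyl carbonate | COC(=O)OC | starting material
14 | methyl 3-[4-methoxy-3,5-bis(3-methylbut-2-en-1-yl)phenyl]-3-oxopropanoate | COc1c(CC=C(C)C)cc(C(=O)CC(=O)OC)cc1CC=C(C)C | intermediate
15 | methyl (S)-3-hydroxy-3-[4-methoxy-3,5-bis(3-methylbut-2-en-1-yl)phenyl]propanoate | COc1c(CC=C(C)C)cc([C@@H](O)CC(=O)OC)cc1CC=C(C)C | intermediate
16 | potassium (S)-3-methoxy-1-[4-methoxy-3,5-bis(3-methylbut-2-en-1-yl)phenyl]-3-oxopropan-1-olate | COc1c(CC=C(C)C)cc([C@@H]([O-])CC(=O)OC)cc1CC=C(C)C.[K+] | intermediate (not isolated)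
17 | 3-chloro-5-(methoxymethoxy)benzyne (triple bond C1–C2, chlorine on C3) | COCOC1=CC#CC(Cl)=C1 | intermediate (not isolated)
18 | (S)-5-chloro-7-(methoxymethoxy)-2-[4-methoxy-3,5-bis(3-methylbut-2-en-1-yl)phenyl]chroman-4-one | COc1c(CC=C(C)C)cc([C@@H]2CC(=O)c3c(Cl)cc(OCOC)cc3O2)cc1CC=C(C)C | intermediate
19 | (S)-7-(methoxymethoxy)-2-[4-methoxy-3,5-bis(3-methylbut-2-en-1-yl)phenyl]chroman-4-one | COc1c(CC=C(C)C)cc([C@@H]2CC(=O)c3ccc(OCOC)cc3O2)cc1CC=C(C)C | intermediate
20 | (S)-7-hydroxy-2-[4-methoxy-3,5-bis(3-methylbut-2-en-1-yl)phenyl]chroman-4-one | COc1c(CC=C(C)C)cc([C@@H]2CC(=O)c3ccc(O)cc3O2)cc1CC=C(C)C | target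

## Step count and least certain steps

Total step count: 11. Longest linear sequence: 7 steps (steps 1–4, then 9–11; equally steps 5–8, then 9–11).

**Step 9 (key step, new method).** Four processes could divert it:
- Quenching of the aryl anion before it reaches the ester, either by proton transfer or by loss of chloride to a second aryne. This would leave an open aryl ether instead of ring C.
- Retro-aldol fragmentation of the potassium alkoxide, which costs material and, through recombination, enantiopurity.
- Base-induced E1cB opening of ring C in the product by methoxide or fluoride, which would racemise C2.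
- Ene reaction of the aryne with the prenyl alkenes.

Fallback with known chemistry, setting out from 14 and returning at 19, so that step 10 is bypassed as well:
- Transfer hydrogenation of 14 with the enantiomeric catalyst RuCl[(R,R)-TsDPEN](p-cymene) would give methyl (R)-3-hydroxy-3-[4-methoxy-3,5-bis(3-methylbut-2-en-1-yl)phenyl]propanoate F1.
- Mitsunobu etherification (PPh3, DIAD, toluene, 0 °C) with 2-bromo-5-(methoxymethoxy)phenol F2 would invert the carbinol to methyl (S)-3-[2-bromo-5-(methoxymethoxy)phenoxy]-3-[4-methoxy-3,5-bis(3-methylbut-2-en-1-yl)phenyl]propanoate F3. F2 would be made from commercial 4-bromoresorcinol with MOMCl/iPr2NEt at the hydroxyl that is not flanked by bromine.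
- Aminolysis with Me(MeO)NH·HCl/AlMe3 would give (S)-3-[2-bromo-5-(methoxymethoxy)phenoxy]-N-methoxy-N-methyl-3-[4-methoxy-3,5-bis(3-methylbut-2-en-1-yl)phenyl]propanamide F4.
- Bromine–lithium exchange (n-BuLi, THF, −100 °C) and Parham cyclization onto the amide would give 19.

**Step 10.** The likely failure is erosion of configuration by reversible opening of ring C during the warm, formate-mediated reduction. A second risk is migration or reduction of the prenyl double bonds by palladium hydride if insertion into the hindered C–Cl bond is slow. Fallback by temporary removal of the ketone, setting out from 18 and returning at 19: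
- NaBH4 (MeOH/THF, 0 °C) would give (2S)-5-chloro-7-(methoxymethoxy)-2-[4-methoxy-3,5-bis(3-methylbut-2-en-1-yl)phenyl]chroman-4-ol F5, as a mixture of C4 epimers, which can no longer ring-open.
- Hydrodechlorination (Pd(OAc)2, XPhos, HCO2Na, DMF, 90 °C) would give (2S)-7-(methoxymethoxy)-2-[4-methoxy-3,5-bis(3-methylbut-2-en-1-yl)phenyl]chroman-4-ol F6.
- Dess–Martin oxidation (NaHCO3, CH2Cl2) would return 19.

**Step 6.** The likely failure is allyl transposition at palladium, which would give the branched 2-methylbut-3-en-2-yl isomer at one or both positions, together with incomplete second coupling at the hindered bromide. Fallback that removes the regiochemical question, setting out from 10 and returning at 12: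
- Stille coupling with allyltributylstannane (Pd(PPh3)4, toluene, 100 °C) would give 1-(3,5-diallyl-4-methoxyphenyl)ethan-1-one F7.
- Cross-metathesis with 2-methylbut-2-ene (second-generation Grubbs catalyst RuCl2(=CHPh)(H2IMes)(PCy3), CH2Cl2, 35 °C) would give 12.

**Step 3.** Three processes could divert it: attack of n-BuLi on the second aryl silyl ether, which would lead to double triflation; elimination of LiCl from the ortho-chloro aryllithium before the silyl shift; and protodesilylation at carbon during the acidic cleavage of the O–Si bond. Fallback in which the oxygens are differentiated before lithiation, setting out from 1 and returning at 8: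
- Statistical monoprotection of 1 (MOMCl, iPr2NEt, CH2Cl2) would give 3-chloro-5-(methoxymethoxy)phenol F8.
- Amine-directed ortho-bromination (NBS, cat. iPr2NH, CH2Cl2, 0 °C) would give 2-bromo-3-chloro-5-(methoxymethoxy)phenol F9, after separation from regioisomers.
- HMDS would give [2-bromo-3-chloro-5-(methoxymethoxy)phenoxy]trimethylsilane F10.
- n-BuLi followed by Tf2O (THF, −90 °C) would give 8 directly.

This fallback exchanges the silyl-ether risk for a regiochemical one in the bromination, which is why it is not the main line.

## Further compounds

F1 | step 9 | methyl (R)-3-hydroxy-3-[4-methoxy-3,5-bis(3-methylbut-2-en-1-yl)phenyl]propanoate | COc1c(CC=C(C)C)cc([C@H](O)CC(=O)OC)cc1CC=C(C)C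
F2 | step 9 | 2-bromo-5-(methoxymethoxy)phenol | COCOc1ccc(Br)c(O)c1
F3 | step 9 | methyl (S)-3-[2-bromo-5-(methoxymethoxy)phenoxy]-3-[4-methoxy-3,5-bis(3-methylbut-2-en-1-yl)phenyl]propanoate | COc1c(CC=C(C)C)cc([C@@H](Oc2cc(OCOC)ccc2Br)CC(=O)OC)cc1CC=C(C)C
F4 | step 9 | (S)-3-[2-bromo-5-(methoxymethoxy)phenoxy]-N-methoxy-N-methyl-3-[4-methoxy-3,5-bis(3-methylbut-2-en-1-yl)phenyl]propanamide | COc1c(CC=C(C)C)cc([C@@H](Oc2cc(OCOC)ccc2Br)CC(=O)N(C)OC)cc1CC=C(C)C
F5 | step 10 | (2S)-5-chloro-7-(methoxymethoxy)-2-[4-methoxy-3,5-bis(3-methylbut-2-en-1-yl)phenyl]chroman-4-ol (C4 epimers) | COc1c(CC=C(C)C)cc([C@@H]2CC(O)c3c(Cl)cc(OCOC)cc3O2)cc1CC=C(C)C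
F6 | step 10 | (2S)-7-(methoxymethoxy)-2-[4-methoxy-3,5-bis(3-methylbut-2-en-1-yl)phenyl]chroman-4-ol (C4 epimers) | COc1c(CC=C(C)C)cc([C@@H]2CC(O)c3ccc(OCOC)cc3O2)cc1CC=C(C)C
F7 | step 6 | 1-(3,5-diallyl-4-methoxyphenyl)ethan-1-one | COc1c(CC=C)cc(C(C)=O)cc1CC=C
F8 | step 3 | 3-chloro-5-(methoxymethoxy)phenol | COCOc1cc(O)cc(Cl)c1
F9 | step 3 | 2-bromo-3-chloro-5-(methoxymethoxy)phenol | COCOc1cc(O)c(Br)c(Cl)c1
F10 | step 3 | [2-bromo-3-chloro-5-(methoxymethoxy)phenoxy]trimethylsilane | COCOc1cc(O[Si](C)(C)C)c(Br)c(Cl)c1
A1 | alternative 1 | (S)-2-[4-methoxy-3,5-bis(3-methylbut-2-en-1-yl)phenyl]-7-(trimethylsilyloxy)chroman-4-one | COc1c(CC=C(C)C)cc([C@@H]2CC(=O)c3ccc(O[Si](C)(C)C)cc3O2)cc1CC=C(C)C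
A2 | alternative 1 | (2S)-2-[4-methoxy-3,5-bis(3-methylbut-2-en-1-yl)phenyl]-5-(phenylsulfinyl)-2,3-dihydro-4H-pyran-4-one | COc1c(CC=C(C)C)cc([C@@H]2CC(=O)C(S(=O)c3ccccc3)=CO2)cc1CC=C(C)C
A3 | alternative 1 | (E)-1-methoxy-3-(trimethylsilyloxy)buta-1,3-diene | CO/C=C/C(=C)O[Si](C)(C)C
A4 | alternative 1 | 4-methoxy-3,5-bis(3-methylbut-2-en-1-yl)benzaldehyde | COc1c(CC=C(C)C)cc(C=O)cc1CC=C(C)C
A5 | alternative 1 | (S)-2-[4-methoxy-3,5-bis(3-methylbut-2-en-1-yl)phenyl]-2,3-dihydro-4H-pyran-4-one | COc1c(CC=C(C)C)cc([C@@H]2CC(=O)C=CO2)cc1CC=C(C)C
A6 | alternative 2 | (S)-2-[4-methoxy-3,5-bis(3-methylbut-2-en-1-yl)phenyl]-7-(triisopropylsilyloxy)chroman-4-one | COc1c(CC=C(C)C)cc([C@@H]2CC(=O)c3ccc(O[Si](C(C)C)(C(C)C)C(C)C)cc3O2)cc1CC=C(C)C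
A7 | alternative 2 | (S)-3-[2-bromo-5-(triisopropylsilyloxy)phenoxy]-N-methoxy-N-methyl-3-[4-methoxy-3,5-bis(3-methylbut-2-en-1-yl)phenyl]propanamide | COc1c(CC=C(C)C)cc([C@@H](Oc2cc(O[Si](C(C)C)(C(C)C)C(C)C)ccc2Br)CC(=O)N(C)OC)cc1CC=C(C)C
A8 | alternative 2 | 2-bromo-5-(triisopropylsilyloxy)phenol | CC(C)[Si](Oc1ccc(Br)c(O)c1)(C(C)C)C(C)C
A9 | alternative 2 | methyl (R)-3-hydroxy-3-[4-methoxy-3,5-bis(3-methylbut-2-en-1-yl)phenyl]propanoate | COc1c(CC=C(C)C)cc([C@H](O)CC(=O)OC)cc1CC=C(C)C
A10 | alternative 3 | (S)-7-(methoxymethoxy)-2-[4-methoxy-3,5-bis(3-methylbut-2-en-1-yl)phenyl]chroman-4-one | COc1c(CC=C(C)C)cc([C@@H]2CC(=O)c3ccc(OCOC)cc3O2)cc1CC=C(C)C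
A11 | alternative 3 | (S)-1-[2-fluoro-4-(methoxymethoxy)phenyl]-3-hydroxy-3-[4-methoxy-3,5-bis(3-methylbut-2-en-1-yl)phenyl]propan-1-one | COc1c(CC=C(C)C)cc([C@@H](O)CC(=O)c2ccc(OCOC)cc2F)cc1CC=C(C)C
A12 | alternative 3 | 1-[2-fluoro-4-(methoxymethoxy)phenyl]ethan-1-one | CC(=O)c1ccc(OCOC)cc1F
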